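The route rests on cutting the bond between vinylic C4 of ring A and the oxymethylene carbon C15 (eudesmane numbering). C15 is an sp3 carbon that bears the ester oxygen and has no β-hydrogen, so it can be delivered as an α-acyloxymethyl stannane. The key step is a last-step Stille coupling of a 15-nor alkenyl bromide (C4–Br, Δ3, acrylate already in place) with (tributylstannyl)methyl (Z)-p-coumarate, which attaches the whole unprotected Z-coumarate side chain in one operation. The bromide is placed by the C3 carbonyl of a Robinson-derived nor-octalone, a temporary activating group later erased by a reductive allylic transposition that also sets C5.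

Key step: step 13

Remark on numbering: eudesmane numbering is used for positions. Ring A is C1–C5 and C10, ring B is C5–C10, C10 carries the methyl group, C7 carries C11, and C15 is the oxymethylene carbon. β is the face of the C10 methyl group, α the opposite face.

Assumptions: commercial (+)-dihydrocarvone contains the C2 epimer, which converges in step 1 through the enamine. Tributyl(iodomethyl)stannane is taken as a purchasable reagent.

Step 1
Reactants: 1 (+)-dihydrocarvone; 2 (R)-1-phenylethylamine; 3 methyl vinyl ketone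
Product: 6 (2S,5R)-2-methyl-2-(3-oxobutyl)-5-(prop-1-en-2-yl)cyclohexan-1-one, via ketimine 4 (not isolated), via Michael adduct imine 5 (not isolated)
Conditions: 2, TsOH (cat.), toluene, reflux (Dean–Stark); then 3, THF, 40 °C; then 10% aq. AcOH, rt
Reagents that add atoms: water, O
Why: Chiral-imine Michael addition: the more substituted secondary enamine tautomer of 4 adds to 3 through a compact aza-ene-like transition state on the face set by the (R)-1-phenylethyl group, which should place the C10 methyl cis to the C7 isopropenyl group before aqueous acid hydrolyses the imine.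

Step 2
Reactants: 6 (2S,5R)-2-methyl-2-(3-oxobutyl)-5-(prop-1-en-2-yl)cyclohexan-1-one
Product: 7 (4aS,7R)-4a-methyl-7-(prop-1-en-2-yl)-4,4a,5,6,7,8-hexahydronaphthalen-2(3H)-one
Conditions: NaOMe, MeOH, rt → 60 °C
Reagents that add atoms: none
Why: Intramolecular aldol condensation (second stage of a Robinson annulation) closes ring A as the conjugated enone without touching C7 or C10.

Step 3
Reactants: 7 (4aS,7R)-4a-methyl-7-(prop-1-en-2-yl)-4,4a,5,6,7,8-hexahydronaphthalen-2(3H)-one
Product: 8 4β,5β-epoxy-15-nor-eudesm-11-en-3-one (major epimer expected)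
Conditions: 30% H2O2, aq. NaOH, MeOH, 0 °C
Reagents that add atoms: hydrogen peroxide, OO
Why: Weitz–Scheffer nucleophilic epoxidation attacks only the electron-poor enone double bond and leaves the isopropenyl group alone; the configuration of the oxirane is irrelevant because both epimers converge in step 4.

Step 4
Reactants: 8 4β,5β-epoxy-15-nor-eudesm-11-en-3-one
Product: 9 (4aS,7R)-1-bromo-4a-methyl-7-(prop-1-en-2-yl)-4,4a,5,6,7,8-hexahydronaphthalen-2(3H)-one
Conditions: 48% aq. HBr, acetone, 0 °C, short contact time
Reagents that add atoms: hydrogen bromide, Br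
Why: Acid-promoted opening of the α,β-epoxy ketone by bromide at C4 followed by dehydration of the tertiary β-hydroxy ketone should give the α-bromoenone, a transformation known for 4,5-epoxy-3-keto steroids, while cold aqueous acid adds to the isopropenyl group much more slowly.

Step 5
Reactants: 9 (4aS,7R)-1-bromo-4a-methyl-7-(prop-1-en-2-yl)-4,4a,5,6,7,8-hexahydronaphthalen-2(3H)-one
Product: 10 (2S,4aS,7R)-1-bromo-4a-methyl-7-(prop-1-en-2-yl)-2,3,4,4a,5,6,7,8-octahydronaphthalen-2-ol
Conditions: NaBH4, CeCl3·7H2O, MeOH, −40 °C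
Reagents that add atoms: none
Why: Luche 1,2-reduction: axial hydride delivery from the α-face, as in 4-en-3-one steroids, should give the pseudo-equatorial 3β-alcohol, cis to the C10 methyl group.

Step 6
Reactants: 10 (2S,4aS,7R)-1-bromo-4a-methyl-7-(prop-1-en-2-yl)-2,3,4,4a,5,6,7,8-octahydronaphthalen-2-ol
Product: 13 (2R,4aS,8aR)-8-bromo-4a-methyl-2-(prop-1-en-2-yl)-1,2,3,4,4a,5,6,8a-octahydronaphthalene, via 3α-sulfonylhydrazine 11 (not isolated), via 3α-allylic diazene 12 (not isolated)
Conditions: 2-nitrobenzenesulfonylhydrazide, PPh3, DEAD, N-methylmorpholine, −30 °C → rt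
Reagents that add atoms: none
Why: Reductive 1,3-transposition of an allylic alcohol: Mitsunobu displacement inverts C3, loss of sulfinic acid gives the 3α-monoalkyl diazene, and its suprafacial retro-ene loss of N2 delivers hydrogen to the α-face of C5, which should give the trans ring fusion and the C3=C4 alkene with bromine on C4.

Step 7
Reactants: 13 (2R,4aS,8aR)-8-bromo-4a-methyl-2-(prop-1-en-2-yl)-1,2,3,4,4a,5,6,8a-octahydronaphthalene
Product: 14 2-[(2R,4aS,8aR)-8-bromo-4a-methyl-1,2,3,4,4a,5,6,8a-octahydronaphthalen-2-yl]prop-2-enal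
Conditions: SeO2, wet dioxane, 80 °C
Reagents that add atoms: selenium dioxide, O=[Se]=O
Why: Riley allylic oxidation (ene reaction, then [2,3]-sigmatropic shift) should oxidise the methyl group of the electron-rich 1,1-disubstituted alkene to the aldehyde, while the bromine-deactivated ring alkene reacts far more slowly.

Step 8
Reactants: 14 2-[(2R,4aS,8aR)-8-bromo-4a-methyl-1,2,3,4,4a,5,6,8a-octahydronaphthalen-2-yl]prop-2-enal
Product: 15 2-[(2R,4aS,8aR)-8-bromo-4a-methyl-1,2,3,4,4a,5,6,8a-octahydronaphthalen-2-yl]prop-2-enoic acid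
Conditions: NaClO2, NaH2PO4, 2-methyl-2-butene, t-BuOH/H2O, 0 °C → rt
Reagents that add atoms: sodium chlorite, [Na+].[O-]Cl=O
Why: Pinnick oxidation converts the 2-substituted acrolein into the acrylic acid without touching either alkene, the hypochlorite by-product being scavenged by 2-methyl-2-butene.

Step 9
Reactants: 15 2-[(2R,4aS,8aR)-8-bromo-4a-methyl-1,2,3,4,4a,5,6,8a-octahydronaphthalen-2-yl]prop-2-enoic acid
Product: 16 methyl 2-[(2R,4aS,8aR)-8-bromo-4a-methyl-1,2,3,4,4a,5,6,8a-octahydronaphthalen-2-yl]prop-2-enoate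
Conditions: MeI, K2CO3, DMF, rt
Reagents that add atoms: iodomethane, CI
Why: SN2 O-alkylation of the carboxylate gives the methyl ester under conditions too mild to move the acrylate double bond or epimerise C7.

Step 10
Reactants: 17 4-[(tert-butyldimethylsilyl)oxy]benzaldehyde; 18 methyl bis(2,2,2-trifluoroethyl)phosphonoacetate
Product: 19 methyl (Z)-3-{4-[(tert-butyldimethylsilyl)oxy]phenyl}prop-2-enoate
Conditions: KHMDS, 18-crown-6, THF, −78 °C
Reagents that add atoms: none
Why: Still–Gennari olefination: the electron-poor trifluoroethyl phosphonate with a dissociated potassium counter-ion eliminates faster than the adducts equilibrate, which should give the Z enoate under kinetic control.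

Step 11
Reactants: 19 methyl (Z)-3-{4-[(tert-butyldimethylsilyl)oxy]phenyl}prop-2-enoate
Product: 20 (Z)-3-(4-hydroxyphenyl)prop-2-enoic acid
Conditions: LiOH, THF/MeOH/H2O, rt, dark; then dilute HCl
Reagents that add atoms: water, O
Why: Saponification, in which hydroxide also cleaves the aryl silyl ether, should give the free Z acid, since no thermal path for Z to E isomerisation is open at room temperature in the dark.

Step 12
Reactants: 20 (Z)-3-(4-hydroxyphenyl)prop-2-enoic acid; 21 tributyl(iodomethyl)stannane
Product: 22 (tributylstannyl)methyl (Z)-3-(4-hydroxyphenyl)prop-2-enoate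
Conditions: KHCO3, DMF, rt, dark
Reagents that add atoms: none
Why: Chemoselective SN2 O-alkylation: hydrogen carbonate deprotonates only the carboxylic acid, so the carboxylate rather than the phenol displaces iodide.

Step 13
Reactants: 16 methyl 2-[(2R,4aS,8aR)-8-bromo-4a-methyl-1,2,3,4,4a,5,6,8a-octahydronaphthalen-2-yl]prop-2-enoate; 22 (tributylstannyl)methyl (Z)-3-(4-hydroxyphenyl)prop-2-enoate
Product: 23 methyl 2-[(2R,4aR,8aR)-8-({[(2Z)-3-(4-hydroxyphenyl)prop-2-enoyl]oxy}methyl)-4a-methyl-1,2,3,4,4a,5,6,8a-octahydronaphthalen-2-yl]prop-2-enoate (target)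
Conditions: Pd2(dba)3 (5 mol %), AsPh3 (20 mol %), CuI (20 mol %), NMP, 70 °C, degassed, dark
Reagents that add atoms: none
Why: Zerovalent palladium inserts into the C4–Br bond of 16, the acyloxymethyl group of 22 is handed from tin to palladium (through a transient organocopper species, helped by coordination of the ester carbonyl oxygen), and reductive elimination forges the C4–C15 bond with the complete side chain attached. The closest known reaction type is the Migita–Kosugi–Stille coupling of (hydroxymethyl)- and (acyloxymethyl)tributylstannanes with alkenyl and aryl halides or enol triflates. No ring is closed and no stereocenter is formed; the position of the ring A double bond (C3=C4) is fixed by the alkenyl bromide and the Z geometry of the coumarate is carried through unchanged. The step needs selective transfer of the oxymethyl group over butyl, secured by the α-oxygen and the absence of β-hydrogens on C15, which also rules out β-hydride elimination. It also needs chemoselectivity in the presence of a free phenol, an acrylate and a Z-enoate, secured by base-free neutral conditions, a weakly donating arsine ligand that neither adds to the enoate nor readily ionises the product allylic ester, moderate temperature and exclusion of light.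

Compound list
1 | (+)-dihydrocarvone, (2R,5R)-2-methyl-5-(prop-1-en-2-yl)cyclohexan-1-one | CC(=C)[C@@H]1CC[C@@H](C)C(=O)C1 | starting material
2 | (R)-1-phenylethylamine | C[C@@H](N)c1ccccc1 | starting material
3 | methyl vinyl ketone (but-3-en-2-one) | CC(=O)C=C | starting material
4 | N-[(1R)-1-phenylethyl] ketimine of 1 (in equilibrium with its secondary enamine) | CC(=C)[C@@H]1CC[C@@H](C)C(=N[C@H](C)c2ccccc2)C1 | intermediate (not isolated)
5 | N-[(1R)-1-phenylethyl] ketimine of diketone 6 at the ring carbonyl (Michael adduct) | CC(=C)[C@@H]1CC[C@@](C)(CCC(C)=O)C(=N[C@H](C)c2ccccc2)C1 | intermediate (not isolated)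
6 | (2S,5R)-2-methyl-2-(3-oxobutyl)-5-(prop-1-en-2-yl)cyclohexan-1-one | CC(=C)[C@@H]1CC[C@@](C)(CCC(C)=O)C(=O)C1 | intermediate
7 | (4aS,7R)-4a-methyl-7-(prop-1-en-2-yl)-4,4a,5,6,7,8-hexahydronaphthalen-2(3H)-one (15-nor-eudesma-4,11-dien-3-one) | CC(=C)[C@@H]1CC[C@@]2(C)CCC(=O)C=C2C1 | intermediate
8 | 4β,5β-epoxy-15-nor-eudesm-11-en-3-one (major epimer; the 4α,5α-epimer converges) | CC(=C)[C@@H]1CC[C@@]2(C)CCC(=O)[C@@H]3O[C@]23C1 | intermediate
9 | (4aS,7R)-1-bromo-4a-methyl-7-(prop-1-en-2-yl)-4,4a,5,6,7,8-hexahydronaphthalen-2(3H)-one (4-bromo-15-nor-eudesma-4,11-dien-3-one) | CC(=C)[C@@H]1CC[C@@]2(C)CCC(=O)C(Br)=C2C1 | intermediate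
10 | (2S,4aS,7R)-1-bromo-4a-methyl-7-(prop-1-en-2-yl)-2,3,4,4a,5,6,7,8-octahydronaphthalen-2-ol (3β-alcohol) | CC(=C)[C@@H]1CC[C@@]2(C)CC[C@H](O)C(Br)=C2C1 | intermediate
11 | N-[(3α)-4-bromo-15-nor-eudesma-4,11-dien-3-yl]-N-(2-nitrophenylsulfonyl)hydrazine | CC(=C)[C@@H]1CC[C@@]2(C)CC[C@@H](N(N)S(=O)(=O)c3ccccc3[N+](=O)[O-])C(Br)=C2C1 | intermediate (not isolated)
12 | (3α)-4-bromo-15-nor-eudesma-4,11-dien-3-yl diazene | CC(=C)[C@@H]1CC[C@@]2(C)CC[C@@H](N=N)C(Br)=C2C1 | intermediate (not isolated)
13 | (2R,4aS,8aR)-8-bromo-4a-methyl-2-(prop-1-en-2-yl)-1,2,3,4,4a,5,6,8a-octahydronaphthalene (4-bromo-15-nor-5α-eudesma-3,11-diene) | CC(=C)[C@@H]1CC[C@@]2(C)CCC=C(Br)[C@@H]2C1 | intermediate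
14 | 2-[(2R,4aS,8aR)-8-bromo-4a-methyl-1,2,3,4,4a,5,6,8a-octahydronaphthalen-2-yl]prop-2-enal | C=C(C=O)[C@@H]1CC[C@@]2(C)CCC=C(Br)[C@@H]2C1 | intermediate
15 | 2-[(2R,4aS,8aR)-8-bromo-4a-methyl-1,2,3,4,4a,5,6,8a-octahydronaphthalen-2-yl]prop-2-enoic acid | C=C(C(=O)O)[C@@H]1CC[C@@]2(C)CCC=C(Br)[C@@H]2C1 | intermediate
16 | methyl 2-[(2R,4aS,8aR)-8-bromo-4a-methyl-1,2,3,4,4a,5,6,8a-octahydronaphthalen-2-yl]prop-2-enoate | C=C(C(=O)OC)[C@@H]1CC[C@@]2(C)CCC=C(Br)[C@@H]2C1 | intermediate
17 | 4-[(tert-butyldimethylsilyl)oxy]benzaldehyde | O=Cc1ccc(O[Si](C)(C)C(C)(C)C)cc1 | starting material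
18 | methyl bis(2,2,2-trifluoroethyl)phosphonoacetate | COC(=O)CP(=O)(OCC(F)(F)F)OCC(F)(F)F | starting material
19 | methyl (Z)-3-{4-[(tert-butyldimethylsilyl)oxy]phenyl}prop-2-enoate | COC(=O)/C=C\c1ccc(O[Si](C)(C)C(C)(C)C)cc1 | intermediate
20 | (Z)-3-(4-hydroxyphenyl)prop-2-enoic acid ((Z)-p-coumaric acid) | OC(=O)/C=C\c1ccc(O)cc1 | intermediate
21 | tributyl(iodomethyl)stannane | CCCC[Sn](CCCC)(CCCC)CI | starting material
22 | (tributylstannyl)methyl (Z)-3-(4-hydroxyphenyl)prop-2-enoate | CCCC[Sn](CCCC)(CCCC)COC(=O)/C=C\c1ccc(O)cc1 | intermediate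
23 | methyl 2-[(2R,4aR,8aR)-8-({[(2Z)-3-(4-hydroxyphenyl)prop-2-enoyl]oxy}methyl)-4a-methyl-1,2,3,4,4a,5,6,8a-octahydronaphthalen-2-yl]prop-2-enoate | C=C(C(=O)OC)[C@@H]1CC[C@@]2(C)CCC=C(COC(=O)/C=C\c3ccc(O)cc3)[C@@H]2C1 | target

Total step count: 13. Longest linear sequence: 10 steps (steps 1–9, then step 13); the stannane fragment takes 3 steps (10–12).

Steps most likely to fail

1. Step 13 (key coupling). What may go wrong: sluggish transfer of the acyloxymethyl group from tin to the hindered alkenylpalladium bromide, ionisation of the product allylic ester by zerovalent palladium, or drift of the coumarate from Z to E on prolonged heating. Fallback, setting out from 16 and returning at 23: Stille hydroxymethylation of 16 with (tributylstannyl)methanol (Pd(PPh3)4, dioxane, 100 °C) should give the allylic alcohol methyl 2-[(2R,4aR,8aR)-8-(hydroxymethyl)-4a-methyl-1,2,3,4,4a,5,6,8a-octahydronaphthalen-2-yl]prop-2-enoate F1. A Mitsunobu esterification of the alcohol with acid 20 (PPh3, DIAD, THF, 0 °C, dark), in which the carboxylic acid reacts in preference to the less acidic phenol, should then give 23.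

2. Step 6 (reductive transposition). What may go wrong: elimination of the activated allylic oxyphosphonium species to a bromodiene instead of displacement, or incomplete inversion at C3, which would erode the trans ring fusion. Fallback, setting out from 10 and returning at 13: formylation of 10 (acetic formic anhydride, pyridine, 0 °C) should give the 3β-formate (2S,4aS,7R)-1-bromo-4a-methyl-7-(prop-1-en-2-yl)-2,3,4,4a,5,6,7,8-octahydronaphthalen-2-yl formate F2. Palladium-catalysed hydrogenolysis of this allylic formate (Pd(acac)2, n-Bu3P, THF, rt) ionises the ester with palladium on the α-face, loses CO2 and passes hydride from palladium to the α-face of C5, so no substitution at C3 is needed; this approach is known to give trans ring junctions from 3β-formates of 4-enes. The 2-bromoallyl palladium intermediate should keep its C–Br bond under these mild conditions, and 13 should result.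

3. Step 7 (allylic oxidation). What may go wrong: over-oxidation, competing oxidation at the ring allylic positions and loss of material on selenium by-products. Fallback, setting out from 13 and returning at 14: ene-type allylic chlorination of the isopropenyl group with hypochlorous acid (Ca(OCl)2, solid CO2, CH2Cl2/H2O, 0 °C) should give the allylic chloride (2R,4aS,8aR)-8-bromo-2-(3-chloroprop-1-en-2-yl)-4a-methyl-1,2,3,4,4a,5,6,8a-octahydronaphthalene F3. Amine N-oxide oxidation of the chloride (N-methylmorpholine N-oxide, MeCN, rt) should then give enal 14.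

Further compounds
F1 | step 13 | methyl 2-[(2R,4aR,8aR)-8-(hydroxymethyl)-4a-methyl-1,2,3,4,4a,5,6,8a-octahydronaphthalen-2-yl]prop-2-enoate | C=C(C(=O)OC)[C@@H]1CC[C@@]2(C)CCC=C(CO)[C@@H]2C1
F2 | step 6 | (2S,4aS,7R)-1-bromo-4a-methyl-7-(prop-1-en-2-yl)-2,3,4,4a,5,6,7,8-octahydronaphthalen-2-yl formate | CC(=C)[C@@H]1CC[C@@]2(C)CC[C@H](OC=O)C(Br)=C2C1
F3 | step 7 | (2R,4aS,8aR)-8-bromo-2-(3-chloroprop-1-en-2-yl)-4a-methyl-1,2,3,4,4a,5,6,8a-octahydronaphthalene | ClCC(=C)[C@@H]1CC[C@@]2(C)CCC=C(Br)[C@@H]2C1
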